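**Retrosynthetic overview**
Numbering: ring A = C1 (CMe2), C2, C3 (CHBr), C4, C5 (C(OH)CH3), C6 (spiro); ring B = C6, C7=C8, C9 (=C12HBr), C10, C11.
Feature: on ring A the C5 hydroxyl is trans to the vinylic carbon C7 (and cis to C11) on the adjacent spiro carbon C6, which is the imprint of an anti opening of a C5–C6 epoxide at C6 by C7.
Endgame disconnections: C3–Br from C3–OH with inversion; C9=C12HBr from a C9 ketone; the C9 ketone from the allylic C9H2.
Key disconnection C6–C7: Lewis-acid opening of a ring A C5–C6 epoxide at C6 by the silicon-bearing carbon of a (Z)-vinylsilane tethered to C6; the epoxide comes from C3-hydroxyl-directed epoxidation of a C5=C6 alkene, itself from Negishi coupling of an actinol enol triflate.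
Ring order: ring A from the chiral pool ((4R,6R)-actinol), ring B closed second in the key step.

Key step: step 9

Remark: (4R,6R)-actinol and 5-(trimethylsilyl)pent-4-yn-1-ol are taken as commercial; spiro compounds are named with the atom numbering given above.

**Step 1**
Reactants: 1 5-(trimethylsilyl)pent-4-yn-1-ol
Product: 2 (Z)-5-(trimethylsilyl)pent-4-en-1-ol
Conditions: i-Bu2AlH (2.5 equiv), Et2O, 0 °C → reflux; then cold dilute H2SO4
Reagents that add atoms: none
Why: In ether the aluminium hydride adds cis across the silylalkyne with aluminium on the silicon-bearing carbon (hydroalumination of a 1-silylalkyne in a donor solvent), and protonolysis with retention gives the (Z)-vinylsilane; the first equivalent only deprotonates the alcohol.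

**Step 2**
Reactants: 2 (Z)-5-(trimethylsilyl)pent-4-en-1-ol
Product: 3 (Z)-(5-iodopent-1-en-1-yl)trimethylsilane
Conditions: PPh3, imidazole, I2, CH2Cl2, 0 °C → rt
Reagents that add atoms: iodine, II
Why: Garegg–Samuelsson (Appel-type) iodination converts the primary alcohol through its oxyphosphonium salt by SN2, and with iodine pre-complexed to PPh3 the vinylsilane should not be iododesilylated.

**Step 3**
Reactants: 4 (4R,6R)-4-hydroxy-2,2,6-trimethylcyclohexan-1-one ((4R,6R)-actinol)
Product: 5 (4R,6R)-4-[(tert-butyldimethylsilyl)oxy]-2,2,6-trimethylcyclohexan-1-one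
Conditions: TBSCl, imidazole, DMF, rt
Reagents that add atoms: tert-butyldimethylsilyl chloride, CC(C)(C)[Si](C)(C)Cl
Why: Imidazole-promoted silylation (Corey protocol) masks the only hydroxyl so that the ketone can be enolized.

**Step 4**
Reactants: 5 (4R,6R)-4-[(tert-butyldimethylsilyl)oxy]-2,2,6-trimethylcyclohexan-1-one
Product: 7 (R)-4-[(tert-butyldimethylsilyl)oxy]-2,6,6-trimethylcyclohex-1-en-1-yl trifluoromethanesulfonate, via lithium enolate 6 (not isolated)
Conditions: LiN(i-Pr)2, THF, −78 → 0 °C; then PhNTf2, −78 °C → rt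
Reagents that add atoms: N-phenylbis(trifluoromethanesulfonimide), O=S(=O)(N(c1ccccc1)S(=O)(=O)C(F)(F)F)C(F)(F)F
Why: The ketone has a single enolizable position (the CH(CH3) carbon; the other α-carbon is quaternary), so one enolate forms and PhNTf2 triflates it on oxygen (McMurry–Scott enol triflate synthesis); the methyl-bearing stereocenter is deliberately erased and the silyloxy group, γ to the carbonyl, cannot be eliminated.

**Step 5**
Reactants: 3 (Z)-(5-iodopent-1-en-1-yl)trimethylsilane; 7 (R)-4-[(tert-butyldimethylsilyl)oxy]-2,6,6-trimethylcyclohex-1-en-1-yl trifluoromethanesulfonate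
Product: 9 tert-butyldimethyl{[(R)-3,5,5-trimethyl-4-[(Z)-5-(trimethylsilyl)pent-4-en-1-yl]cyclohex-3-en-1-yl]oxy}silane, via alkylzinc iodide 8 (not isolated)
Conditions: 3, Zn dust (activated with BrCH2CH2Br, Me3SiCl), LiCl, THF, 40 °C; then 7, Pd(dppf)Cl2 (5 mol %; dppf = 1,1'-bis(diphenylphosphino)ferrocene), THF, 60 °C
Reagents that add atoms: none
Why: Knochel zinc insertion into the primary iodide followed by Negishi sp3–sp2 coupling, in which the bidentate dppf ligand favours reductive elimination over β-hydride elimination, joins the chain to the hindered tetrasubstituted enol triflate (2,6,6-trimethylcyclohexenyl triflates are known coupling partners); vinylsilane and silyl ether are inert to alkylzinc and palladium.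

**Step 6**
Reactants: 9 tert-butyldimethyl{[(R)-3,5,5-trimethyl-4-[(Z)-5-(trimethylsilyl)pent-4-en-1-yl]cyclohex-3-en-1-yl]oxy}silane
Product: 10 (R)-3,5,5-trimethyl-4-[(Z)-5-(trimethylsilyl)pent-4-en-1-yl]cyclohex-3-en-1-ol
Conditions: Bu4NF, THF, 0 °C → rt
Reagents that add atoms: none
Why: Fluoride cleaves the secondary silyl ether (desilylation) while the carbon-bound vinylic trimethylsilyl group, which has no β-oxygen to activate it, should stay in place.

**Step 7**
Reactants: 10 (R)-3,5,5-trimethyl-4-[(Z)-5-(trimethylsilyl)pent-4-en-1-yl]cyclohex-3-en-1-ol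
Product: 11 (1S,3S,6R)-1,5,5-trimethyl-6-[(Z)-5-(trimethylsilyl)pent-4-en-1-yl]-7-oxabicyclo[4.1.0]heptan-3-ol (epoxide oxygen cis to the hydroxyl)
Conditions: VO(acac)2 (5 mol %), t-BuOOH (in decane), CH2Cl2, 0 °C → rt
Reagents that add atoms: tert-butyl hydroperoxide, CC(C)(C)OO
Why: Hydroxyl-directed epoxidation (Sharpless–Michaelson): the vanadium alkoxide of the homoallylic hydroxyl delivers oxygen to its own face of the tetrasubstituted ring alkene, which sets C5 and C6 with the epoxide cis to the C3 oxygen, and the remote vinylsilane, lacking a directing group, is left alone.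

**Step 8**
Reactants: 11 (1S,3S,6R)-1,5,5-trimethyl-6-[(Z)-5-(trimethylsilyl)pent-4-en-1-yl]-7-oxabicyclo[4.1.0]heptan-3-ol
Product: 12 tert-butyldimethyl{[(1S,3S,6R)-1,5,5-trimethyl-6-[(Z)-5-(trimethylsilyl)pent-4-en-1-yl]-7-oxabicyclo[4.1.0]heptan-3-yl]oxy}silane
Conditions: TBSCl, imidazole, DMF, rt
Reagents that add atoms: tert-butyldimethylsilyl chloride, CC(C)(C)[Si](C)(C)Cl
Why: Imidazole-promoted silylation under non-acidic conditions shields the hydroxyl from the aluminium Lewis acid of the next step without opening the tetrasubstituted epoxide.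

**Step 9**
Reactants: 12 tert-butyldimethyl{[(1S,3S,6R)-1,5,5-trimethyl-6-[(Z)-5-(trimethylsilyl)pent-4-en-1-yl]-7-oxabicyclo[4.1.0]heptan-3-yl]oxy}silane
Product: 13 (3S,5S,6S)-3-[(tert-butyldimethylsilyl)oxy]-1,1,5-trimethylspiro[5.5]undec-7-en-5-ol (C5–OH cis to the C3 oxygen and trans to C7)
Conditions: MeAlCl2 (2 equiv, hexanes), CH2Cl2, −78 °C; quench Et3N, then aq. NaHCO3
Reagents that add atoms: none
Why: MeAlCl2 binds the epoxide oxygen and loosens the C6–O bond, the silicon-bearing carbon C7 of the (Z)-vinylsilane attacks C6 from the face opposite the oxygen, and the β-silyl cation at C8 collapses by loss of Me3SiCl to the cis ring alkene C7=C8. The closest known reaction type is the Lewis-acid-promoted, epoxide-initiated cation–olefin cyclization terminated by a vinylsilane (ipso substitution); what is different here is that the epoxide is tetrasubstituted and the tether sits on the attacked carbon. Ring B closes by a 6-exo-tet opening at the epoxide that is endocyclic (6-endo) with respect to the vinylsilane, whereas attack on C5 would require a seven-membered ring. C6 is set by inversion (C7 enters anti to the departing oxygen and C11 swings to the oxygen side), and C5 keeps the oxygen and methyl placed by the directed epoxidation, so both centers trace back to the actinol carbinol carbon. The step needs C6–O rather than C5–O cleavage and ring closure faster than a 1,2-shift of the activated epoxide to a ketone; the tether on C6, the low temperature and the proton-scavenging alkylaluminium Lewis acid are expected to secure this.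

**Step 10**
Reactants: 13 (3S,5S,6S)-3-[(tert-butyldimethylsilyl)oxy]-1,1,5-trimethylspiro[5.5]undec-7-en-5-ol
Product: 14 tert-butyldimethyl{[(3S,5S,6S)-1,1,5-trimethyl-5-[(triethylsilyl)oxy]spiro[5.5]undec-7-en-3-yl]oxy}silane
Conditions: Et3SiOTf, 2,6-lutidine, CH2Cl2, −78 → 0 °C
Reagents that add atoms: triethylsilyl trifluoromethanesulfonate, CC[Si](CC)(CC)OS(=O)(=O)C(F)(F)F
Why: Silylation of the hindered tertiary alcohol with a silyl triflate masks the C5 hydroxyl, whose alkoxide could otherwise open ring A by a vinylogous retro-aldol once the C9 ketone is in place.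

**Step 11**
Reactants: 14 tert-butyldimethyl{[(3S,5S,6S)-1,1,5-trimethyl-5-[(triethylsilyl)oxy]spiro[5.5]undec-7-en-3-yl]oxy}silane
Product: 15 (3S,5S,6S)-3-[(tert-butyldimethylsilyl)oxy]-1,1,5-trimethyl-5-[(triethylsilyl)oxy]spiro[5.5]undec-7-en-9-one
Conditions: Rh2(cap)4 (1 mol %; cap = caprolactamate), t-BuOOH (70% aq., 5 equiv), K2CO3 (0.5 equiv), CH2Cl2, rt
Reagents that add atoms: tert-butyl hydroperoxide, CC(C)(C)OO
Why: Doyle allylic oxidation (tert-butylperoxyl radical chain): C9 is the only allylic CH2 because C6 is quaternary, and the delocalized allyl radical should be trapped at C9 and not at the neopentyl C7, giving the untransposed 4,4-disubstituted cyclohexenone.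

**Step 12**
Reactants: 15 (3S,5S,6S)-3-[(tert-butyldimethylsilyl)oxy]-1,1,5-trimethyl-5-[(triethylsilyl)oxy]spiro[5.5]undec-7-en-9-one
Product: 16 {[(3S,5S,6S,9E)-9-(bromomethylidene)-1,1,5-trimethyl-5-[(triethylsilyl)oxy]spiro[5.5]undec-7-en-3-yl]oxy}(tert-butyl)dimethylsilane
Conditions: Ph3P(CH2Br)Br, KOtBu, THF, −78 °C; then 15, −78 °C → rt
Reagents that add atoms: (bromomethyl)triphenylphosphonium bromide, BrC[P+](c1ccccc1)(c1ccccc1)c1ccccc1.[Br-]
Why: Wittig bromomethylenation with Ph3P=CHBr adds 1,2 to the enone carbonyl, and the bromine is expected to settle preferentially on the side of the C10 methylene, away from C8 (E), the minor Z isomer being removed by chromatography; both silyl ethers tolerate the ylide and KOtBu.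

**Step 13**
Reactants: 16 {[(3S,5S,6S,9E)-9-(bromomethylidene)-1,1,5-trimethyl-5-[(triethylsilyl)oxy]spiro[5.5]undec-7-en-3-yl]oxy}(tert-butyl)dimethylsilane
Product: 17 (3S,5S,6S,9E)-9-(bromomethylidene)-1,1,5-trimethylspiro[5.5]undec-7-ene-3,5-diol
Conditions: Bu4NF (excess), THF, 0 °C → 40 °C
Reagents that add atoms: none
Why: Fluoride removes both silyl ethers (desilylation), the tertiary triethylsilyl ether needing gentle warming, and the bromodiene is inert to fluoride.

**Step 14**
Reactants: 17 (3S,5S,6S,9E)-9-(bromomethylidene)-1,1,5-trimethylspiro[5.5]undec-7-ene-3,5-diol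
Product: 18 (3R,5S,6S,9E)-3-bromo-9-(bromomethylidene)-1,1,5-trimethylspiro[5.5]undec-7-en-5-ol
Conditions: CBr4, PPh3, 2,6-lutidine, CH2Cl2, 0 °C → rt
Reagents that add atoms: carbon tetrabromide, BrC(Br)(Br)Br
Why: Appel reaction: the secondary C3 hydroxyl should form the oxyphosphonium salt far faster than the tertiary C5 hydroxyl beside the spiro carbon, and bromide displaces it by SN2 with inversion through the ring-flipped chair with axial C3–O, turning the (3S)-alcohol into the (3R)-bromide trans to the C5 hydroxyl.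

**Compound list**
1 | 5-(trimethylsilyl)pent-4-yn-1-ol | C[Si](C)(C)C#CCCCO | starting material
2 | (Z)-5-(trimethylsilyl)pent-4-en-1-ol | C[Si](C)(C)/C=C\CCCO | intermediate
3 | (Z)-(5-iodopent-1-en-1-yl)trimethylsilane | C[Si](C)(C)/C=C\CCCI | intermediate
4 | (4R,6R)-4-hydroxy-2,2,6-trimethylcyclohexan-1-one ((4R,6R)-actinol) | CC1(C)C[C@H](O)C[C@@H](C)C1=O | starting material
5 | (4R,6R)-4-[(tert-butyldimethylsilyl)oxy]-2,2,6-trimethylcyclohexan-1-one | CC1(C)C[C@H](O[Si](C)(C)C(C)(C)C)C[C@@H](C)C1=O | intermediate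
6 | lithium (R)-4-[(tert-butyldimethylsilyl)oxy]-2,6,6-trimethylcyclohex-1-en-1-olate | CC1(C)C[C@H](O[Si](C)(C)C(C)(C)C)CC(C)=C1[O-].[Li+] | intermediate
7 | (R)-4-[(tert-butyldimethylsilyl)oxy]-2,6,6-trimethylcyclohex-1-en-1-yl trifluoromethanesulfonate | CC1(C)C[C@H](O[Si](C)(C)C(C)(C)C)CC(C)=C1OS(=O)(=O)C(F)(F)F | intermediate
8 | (Z)-[5-(trimethylsilyl)pent-4-en-1-yl]zinc iodide | C[Si](C)(C)/C=C\CCC[Zn]I | intermediate
9 | tert-butyldimethyl{[(R)-3,5,5-trimethyl-4-[(Z)-5-(trimethylsilyl)pent-4-en-1-yl]cyclohex-3-en-1-yl]oxy}silane | CC1(C)C[C@H](O[Si](C)(C)C(C)(C)C)CC(C)=C1CCC/C=C\[Si](C)(C)C | intermediate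
10 | (R)-3,5,5-trimethyl-4-[(Z)-5-(trimethylsilyl)pent-4-en-1-yl]cyclohex-3-en-1-ol | CC1(C)C[C@H](O)CC(C)=C1CCC/C=C\[Si](C)(C)C | intermediate
11 | (1S,3S,6R)-1,5,5-trimethyl-6-[(Z)-5-(trimethylsilyl)pent-4-en-1-yl]-7-oxabicyclo[4.1.0]heptan-3-ol | CC1(C)C[C@H](O)C[C@]2(C)O[C@]12CCC/C=C\[Si](C)(C)C | intermediate
12 | tert-butyldimethyl{[(1S,3S,6R)-1,5,5-trimethyl-6-[(Z)-5-(trimethylsilyl)pent-4-en-1-yl]-7-oxabicyclo[4.1.0]heptan-3-yl]oxy}silane | CC1(C)C[C@H](O[Si](C)(C)C(C)(C)C)C[C@]2(C)O[C@]12CCC/C=C\[Si](C)(C)C | intermediate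
13 | (3S,5S,6S)-3-[(tert-butyldimethylsilyl)oxy]-1,1,5-trimethylspiro[5.5]undec-7-en-5-ol | CC1(C)C[C@H](O[Si](C)(C)C(C)(C)C)C[C@](C)(O)[C@@]12C=CCCC2 | intermediate
14 | tert-butyldimethyl{[(3S,5S,6S)-1,1,5-trimethyl-5-[(triethylsilyl)oxy]spiro[5.5]undec-7-en-3-yl]oxy}silane | CC1(C)C[C@H](O[Si](C)(C)C(C)(C)C)C[C@](C)(O[Si](CC)(CC)CC)[C@@]12C=CCCC2 | intermediate
15 | (3S,5S,6S)-3-[(tert-butyldimethylsilyl)oxy]-1,1,5-trimethyl-5-[(triethylsilyl)oxy]spiro[5.5]undec-7-en-9-one | CC1(C)C[C@H](O[Si](C)(C)C(C)(C)C)C[C@](C)(O[Si](CC)(CC)CC)[C@@]12C=CC(=O)CC2 | intermediate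
16 | {[(3S,5S,6S,9E)-9-(bromomethylidene)-1,1,5-trimethyl-5-[(triethylsilyl)oxy]spiro[5.5]undec-7-en-3-yl]oxy}(tert-butyl)dimethylsilane | CC1(C)C[C@H](O[Si](C)(C)C(C)(C)C)C[C@](C)(O[Si](CC)(CC)CC)[C@@]12C=C/C(=C/Br)CC2 | intermediate
17 | (3S,5S,6S,9E)-9-(bromomethylidene)-1,1,5-trimethylspiro[5.5]undec-7-ene-3,5-diol | CC1(C)C[C@H](O)C[C@](C)(O)[C@@]12C=C/C(=C/Br)CC2 | intermediate
18 | (3R,5S,6S,9E)-3-bromo-9-(bromomethylidene)-1,1,5-trimethylspiro[5.5]undec-7-en-5-ol | CC1(C)C[C@@H](Br)C[C@](C)(O)[C@@]12C=C/C(=C/Br)CC2 | target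

Total step count: 14. Longest linear sequence: 12 steps (steps 3 to 14 from actinol 4; the chain from 1 through steps 1, 2 and 5 to 14 is equally long).

**Steps most likely to fail**

1. Step 9. The activated tetrasubstituted epoxide may rearrange by a 1,2-shift to a ketone, or ionize at C5, before the weakly nucleophilic vinylsilane closes the ring. The fallback uses a far more nucleophilic terminator and functionalizes ring B from a C8 ketone; it sets out from 12 and comes back at 16, replacing steps 9 to 12.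
   - Oxidative cleavage of the vinylsilane (OsO4 cat., NaIO4, 2,6-lutidine, dioxane–H2O) would give the C8 aldehyde F1.
   - MeMgBr (THF, −78 °C) would give the secondary alcohol F2, and Dess–Martin periodinane the methyl ketone F3.
   - LiN(i-Pr)2 then TBSCl/HMPA (THF, −78 °C) would give the terminal silyl enol ether F4.
   - MeAlCl2 (CH2Cl2, −78 °C) should close ring B through the enol ether CH2 (C7) onto C6 with the same inversion, giving the spiro C8 ketone F5; epoxide-initiated cyclizations terminated by silyl enol ethers under MeAlCl2 are established in polyene synthesis.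
   - Et3SiOTf/2,6-lutidine would give the bis-silyl ketone F6.
   - Formylation on the unhindered C9 side (NaH, HCO2Et, THF) would give the hydroxymethylidene ketone F7.
   - Ph3PBr2/Et3N should convert F7 into the (E)-bromomethylidene ketone F8, with bromine anti to the carbonyl.
   - Luche reduction (NaBH4, CeCl3·7H2O, MeOH) would give the allylic alcohol F9, and syn-dehydration toward C7, the only carbon with a β-hydrogen (Burgess reagent, toluene, 50 °C), would give 16.

2. Step 12. Oxaphosphetane formation may discriminate poorly between the two flanks of the C9 carbonyl, so that the bromine geometry is not controlled. The fallback sets the geometry with a temporary C8 carbonyl; it sets out from 14 and comes back at 16, replacing steps 11 and 12.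
   - Hydroboration–oxidation (BH3·SMe2, THF; then NaOH, H2O2), with boron going to C8 away from the spiro carbon, would give the C8 alcohol F10.
   - Dess–Martin oxidation would give the ketone F6, which is carried through F7, F8 and F9 to 16 exactly as in the first fallback.

3. Step 14. The oxyphosphonium salt may eliminate to a ring alkene, or the neighbouring tertiary C5 hydroxyl may be drawn in (cyclic phosphorane, ionization), instead of clean invertive displacement. The fallback sets out from 17 and comes back at 18.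
   - SOCl2/Et3N (CH2Cl2, 0 °C) would give the six-membered cyclic sulfite F11, which locks ring A in the chair with both C–O bonds axial.
   - LiBr (DMF, 70 °C) should open it at the secondary carbon C3 with inversion, bromide entering from the open equatorial direction.
   - Aqueous acid would hydrolyse the C5 sulfite half-ester with loss of SO2 to give 18.

**Further compounds**
F1 | step 9 | 4-[(1R,4S,6S)-4-[(tert-butyldimethylsilyl)oxy]-2,2,6-trimethyl-7-oxabicyclo[4.1.0]heptan-1-yl]butanal | CC1(C)C[C@H](O[Si](C)(C)C(C)(C)C)C[C@]2(C)O[C@]12CCCC=O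
F2 | step 9 | 5-[(1R,4S,6S)-4-[(tert-butyldimethylsilyl)oxy]-2,2,6-trimethyl-7-oxabicyclo[4.1.0]heptan-1-yl]pentan-2-ol (carbinol epimers) | CC1(C)C[C@H](O[Si](C)(C)C(C)(C)C)C[C@]2(C)O[C@]12CCCC(C)O
F3 | step 9 | 5-[(1R,4S,6S)-4-[(tert-butyldimethylsilyl)oxy]-2,2,6-trimethyl-7-oxabicyclo[4.1.0]heptan-1-yl]pentan-2-one | CC1(C)C[C@H](O[Si](C)(C)C(C)(C)C)C[C@]2(C)O[C@]12CCCC(C)=O
F4 | step 9 | tert-butyl{[5-[(1R,4S,6S)-4-[(tert-butyldimethylsilyl)oxy]-2,2,6-trimethyl-7-oxabicyclo[4.1.0]heptan-1-yl]pent-1-en-2-yl]oxy}dimethylsilane | CC1(C)C[C@H](O[Si](C)(C)C(C)(C)C)C[C@]2(C)O[C@]12CCCC(=C)O[Si](C)(C)C(C)(C)C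
F5 | step 9 | (3S,5S,6S)-3-[(tert-butyldimethylsilyl)oxy]-5-hydroxy-1,1,5-trimethylspiro[5.5]undecan-8-one | CC1(C)C[C@H](O[Si](C)(C)C(C)(C)C)C[C@](C)(O)[C@@]12CC(=O)CCC2
F6 | step 9 | (3S,5S,6S)-3-[(tert-butyldimethylsilyl)oxy]-1,1,5-trimethyl-5-[(triethylsilyl)oxy]spiro[5.5]undecan-8-one | CC1(C)C[C@H](O[Si](C)(C)C(C)(C)C)C[C@](C)(O[Si](CC)(CC)CC)[C@@]12CC(=O)CCC2
F7 | step 9 | (3S,5S,6S)-3-[(tert-butyldimethylsilyl)oxy]-9-(hydroxymethylidene)-1,1,5-trimethyl-5-[(triethylsilyl)oxy]spiro[5.5]undecan-8-one (chelated enol of the 9-formyl ketone) | CC1(C)C[C@H](O[Si](C)(C)C(C)(C)C)C[C@](C)(O[Si](CC)(CC)CC)[C@@]12CC(=O)/C(=C\O)CC2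
F8 | step 9 | (3S,5S,6S,9E)-9-(bromomethylidene)-3-[(tert-butyldimethylsilyl)oxy]-1,1,5-trimethyl-5-[(triethylsilyl)oxy]spiro[5.5]undecan-8-one | CC1(C)C[C@H](O[Si](C)(C)C(C)(C)C)C[C@](C)(O[Si](CC)(CC)CC)[C@@]12CC(=O)/C(=C/Br)CC2
F9 | step 9 | (3S,5S,6S,9E)-9-(bromomethylidene)-3-[(tert-butyldimethylsilyl)oxy]-1,1,5-trimethyl-5-[(triethylsilyl)oxy]spiro[5.5]undecan-8-ol (C8 epimers) | CC1(C)C[C@H](O[Si](C)(C)C(C)(C)C)C[C@](C)(O[Si](CC)(CC)CC)[C@@]12CC(O)/C(=C/Br)CC2
F10 | step 12 | (3S,5S,6S)-3-[(tert-butyldimethylsilyl)oxy]-1,1,5-trimethyl-5-[(triethylsilyl)oxy]spiro[5.5]undecan-8-ol (C8 epimers) | CC1(C)C[C@H](O[Si](C)(C)C(C)(C)C)C[C@](C)(O[Si](CC)(CC)CC)[C@@]12CC(O)CCC2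
F11 | step 14 | cyclic sulfite of diol 17 (O–S(=O)–O bridge between C3 and C5, both oxygens on the face opposite C7) | CC1(C)C[C@@H]2OS(=O)O[C@@](C)(C2)[C@@]13C=C/C(=C/Br)CC3
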